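The slowness of Wednesday's run is what has to be reckoned with: its electrophile lost 34.7% of its charge by 8.00 h, then 12 percentage points in the following 32.0 h, and the readings balance against target.

| flask | electrophile | free base | protonated nucleophile | remark | time |
|---|---|---|---|---|---|
| Wednesday's | 20 mM | 11 mM | 16 mM | run made earlier |  |
| north | 20 mM | 16.0 mM | 16.0 mM |  | 2.5 d |
| north-east | 20 mM | 21.0 mM | 16.0 mM |  | 2.5 d |
| east | 20 mM | 27.0 mM | 16.0 mM |  | 2.5 d |

- Wednesday's (time / h: electrophile / %, target / %): 8.00: 65.3, 35.0; 15.0: 60.5, 38.6; 20.0: 58.6, 40.7; 30.0: 55.3, 44.4; 40.0: 53.0, 46.4

(readings scatter by 0.3 percentage points)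

- no earlier run changes the charge of free base; that part of a forecast is a guess

1. part of the electrophile that has reacted at the end, north
2. part of the electrophile that has reacted at the end, north-east
3. part of the electrophile that has reacted at the end, east
4. what raising the concentration of free base from its lowest to its highest value here does to the part of the electrophile that has reacted (changes below 5 percentage points count as none) (it falls / it rises / no change)

The reckoning here supposes a balance of the free base. Each free base unmasks one protonated nucleophile, and each electrophile that reacts takes one nucleophile and sets free one acid, which a second nucleophile binds. The fast stage then ends at a knee, x = K/2, where x is the electrophile reacted and K the free base charged. On Wednesday the knee is 5.50 mM, and the first reading, 6.94 mM, already stands past it. Past the knee the acid set free is the surplus s = 2x − K, and the rate is κ·E·(N − x)/s, with E the electrophile left and N the protonated nucleophile charged. So s² climbs in time with slope 4κ·E·(N − x). Between the outer readings x reaches 9.40 mM, so s goes from 2.88 mM to 7.80 mM. Midway E is 11.8 mM and N − x is 7.83 mM, which gives the stall constant, the coefficient of that climb, as a reading: 0.00443 h⁻¹.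

Holding the slope at its knee value for 2.5 d gives x of 13.1 mM, 14.2 mM and 15.6 mM for north, north-east and east. That slope is the weak link, since it falls as x grows. Taking it midway between knee and first answer gives 58.6%, 66.1% and 74.8%.

The forecast, reasoning that “the growing conjugate acid buffers down the free nucleophile”, says 61%, 67% and 72%, and of the trend, it rises. It stands above this reckoning in north and below it in east.

The flasks give 57.8%, 64.9% and 73.0%: it rises, by 15 points.

    nucleophile + target → over-reaction product (k = 1.40 M⁻¹ h⁻¹)
    electrophile + nucleophile → acid set free + target (k = 36.0 M⁻¹ h⁻¹)
    nucleophile + acid set free ⇌ protonated nucleophile, settled at all times (K = 7200 M⁻¹)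
    crystals ⇌ acid set free, rate k4*(cs4 - [acid set free]) while solid is left; crystals form when [acid set free] > cs4 (solubility = 6.90 mM, k = 0.290 h⁻¹)
    acid set free + free base ⇌ salt of the base, settled at all times (K = 4.40 × 10⁶ M⁻¹)

The neighbour is north-east itself, read at 6.0 d. At 2.50 d its free base, the first charge to run out, stands at 0% of its charge against 35% for the electrophile. From the 64.9% reacted then, the reckoned surplus is 4.97 mM. The stall constant, with the slope taken at that moment's electrophile and protonated nucleophile, carries s² on for a further 84.0 h and gives 71.2%. The flask at 6.0 d stands at 69.5%, with target at 67.6%.

The runs are calculated with made-up constants; the scatter is artificial.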